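**Strategy**

Everything rests on cutting the C3–C4 bond of the pyranone (ring C). In the flavonol, C3 (enol OH) and C4 (C=O) are adjacent oxygen-bearing carbons, the enol form of a 1,2-diketone, so each can be traced back to a formyl carbon. An N-heterocyclic carbene should turn one formyl group of an aryl ether dialdehyde into an acyl anion equivalent that adds to the other, forming C3–C4 and ring C in one operation. The precursor is the A-ring salicylaldehyde whose phenolic oxygen (future O1) carries the benzylic carbon (future C2) of the B-ring arylacetaldehyde; all hydroxyls are benzyl ethers and the side-chain stereocentre comes from the (R)-Roche ester.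

Key step: step 13

Remarks on the chemistry:
- Methyl 2-(3-bromo-4-hydroxyphenyl)acetate is assumed to be purchasable; it already holds the two carbons (C2 and C3) that the B-ring half gives to ring C.
- The side-chain centre is never touched. It is R in 1–3 and S from 4 onward only because the CIP priorities change.
- Compounds 10, 17, 18, 19 and 20 are epimer mixtures at the aryloxy carbon. This does not matter, because that carbon becomes sp2 in step 14.
- Benzyl ethers are used on all three hydroxyls. They keep the A-ring aryloxide electron-rich, hence a poor leaving group next to the aliphatic aldehyde of 19, and they all fall in one hydrogenolysis.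

**Route**

Step 1
Reactants: 1 methyl (R)-3-hydroxy-2-methylpropanoate
Product: 2 methyl (R)-3-(benzyloxy)-2-methylpropanoate
Conditions: BnOC(=NH)CCl3, TfOH (cat.), CH2Cl2/cyclohexane, 0 °C → rt
Reagents that add atoms: benzyl 2,2,2-trichloroacetimidate, N=C(OCc1ccccc1)C(Cl)(Cl)Cl
Why: Acid-catalysed O-benzylation with the trichloroacetimidate avoids base, so the enolisable α-stereocentre of the ester should stay intact.

Step 2
Reactants: 2 methyl (R)-3-(benzyloxy)-2-methylpropanoate
Product: 3 (R)-3-(benzyloxy)-2-methylpropanal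
Conditions: DIBAL-H (1.05 equiv), CH2Cl2, −78 °C; Rochelle salt work-up; crude used at once
Reagents that add atoms: none
Why: Partial DIBAL reduction of the ester at low temperature should stop at the tetrahedral aluminium hemiacetal, which gives the aldehyde on work-up without epimerisation if it is not stored.

Step 3
Reactants: 3 (R)-3-(benzyloxy)-2-methylpropanal
Product: 4 benzyl (2S)-2-methylbut-3-en-1-yl ether
Conditions: Ph3PCH3Br, KHMDS, THF, 0 °C; then 3, −78 → 0 °C
Reagents that add atoms: methyltriphenylphosphonium bromide, C[P+](c1ccccc1)(c1ccccc1)c1ccccc1.[Br-]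
Why: Wittig methylenation with the salt-free non-stabilised ylide is fast at low temperature, so the α-stereocentre should be carried over unchanged.

Step 4
Reactants: 5 methyl 2-(3-bromo-4-hydroxyphenyl)acetate
Product: 6 methyl 2-[4-(benzyloxy)-3-bromophenyl]acetate
Conditions: BnBr, K2CO3, DMF, rt
Reagents that add atoms: benzyl bromide, BrCc1ccccc1
Why: Williamson etherification of the phenol, which carbonate deprotonates far more readily than the arylacetate α-position.

Step 5
Reactants: 4 benzyl (2S)-2-methylbut-3-en-1-yl ether; 6 methyl 2-[4-(benzyloxy)-3-bromophenyl]acetate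
Product: 8 methyl 2-{4-(benzyloxy)-3-[(3S)-4-(benzyloxy)-3-methylbutyl]phenyl}acetate, via alkylborane 7 (not isolated)
Conditions: 9-BBN, THF, rt; then 6, Pd(dppf)Cl2 (5 mol %), aq. K3PO4, DMF, 60 °C
Reagents that add atoms: none
Why: Anti-Markovnikov hydroboration of the terminal alkene followed by B-alkyl Suzuki–Miyaura coupling joins the sp3 chain to the aryl bromide without touching the stereocentre or the ester.

Step 6
Reactants: 8 methyl 2-{4-(benzyloxy)-3-[(3S)-4-(benzyloxy)-3-methylbutyl]phenyl}acetate
Product: 10 methyl 2-bromo-2-{4-(benzyloxy)-3-[(3S)-4-(benzyloxy)-3-methylbutyl]phenyl}acetate (both configurations at the bromine-bearing carbon), via silyl ketene acetal 9 (not isolated)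
Conditions: LiHMDS, THF, −78 °C; TMSCl; then NBS, −78 → 0 °C
Reagents that add atoms: N-bromosuccinimide, O=C1CCC(=O)N1Br
Why: Electrophilic α-bromination through the silyl ketene acetal places bromine only at the ester α-carbon and avoids the radical conditions that would attack the other benzylic positions.

Step 7
Reactants: 11 3-hydroxy-4,5-dimethoxybenzaldehyde
Product: 13 4,5-dimethoxybenzene-1,3-diol, via aryl formate 12 (not isolated)
Conditions: 30% H2O2, H2SO4 (cat.), MeOH, rt, under N2
Reagents that add atoms: hydrogen peroxide, OO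
Why: Acid-catalysed Dakin oxidation, in which the electron-rich aryl group (para-methoxy) migrates to oxygen and the resulting formate is methanolysed in the same flask.

Step 8
Reactants: 13 4,5-dimethoxybenzene-1,3-diol
Product: 15 4,6-dihydroxy-2,3-dimethoxybenzaldehyde, via iminium salt 14 (not isolated)
Conditions: POCl3, DMF, MeCN, 0 °C → rt; then H2O, 50 °C
Reagents that add atoms: N,N-dimethylformamide, CN(C)C=O; water, O
Why: Vilsmeier–Haack formylation of a resorcinol should go to the ring carbon para to one hydroxyl and ortho to the other (C6), not to the carbon between the two hydroxyls.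

Step 9
Reactants: 15 4,6-dihydroxy-2,3-dimethoxybenzaldehyde
Product: 16 4-(benzyloxy)-6-hydroxy-2,3-dimethoxybenzaldehyde
Conditions: BnBr (1.05 equiv), NaHCO3, MeCN, 70 °C
Reagents that add atoms: benzyl bromide, BrCc1ccccc1
Why: Regioselective Williamson etherification, since the hydroxyl para to the formyl group is the more acidic and the ortho hydroxyl is held back by its hydrogen bond to the carbonyl.

Step 10
Reactants: 16 4-(benzyloxy)-6-hydroxy-2,3-dimethoxybenzaldehyde; 10 methyl 2-bromo-2-{4-(benzyloxy)-3-[(3S)-4-(benzyloxy)-3-methylbutyl]phenyl}acetate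
Product: 17 methyl 2-[5-(benzyloxy)-2-formyl-3,4-dimethoxyphenoxy]-2-{4-(benzyloxy)-3-[(3S)-4-(benzyloxy)-3-methylbutyl]phenyl}acetate
Conditions: K2CO3, DMF, rt
Reagents that add atoms: none
Why: SN2 O-alkylation of the phenoxide by the doubly activated (benzylic and α-carbonyl) bromide, run at room temperature so that the product does not go on to an aldol ring closure.

Step 11
Reactants: 17 methyl 2-[5-(benzyloxy)-2-formyl-3,4-dimethoxyphenoxy]-2-{4-(benzyloxy)-3-[(3S)-4-(benzyloxy)-3-methylbutyl]phenyl}acetate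
Product: 18 2-[5-(benzyloxy)-2-(hydroxymethyl)-3,4-dimethoxyphenoxy]-2-{4-(benzyloxy)-3-[(3S)-4-(benzyloxy)-3-methylbutyl]phenyl}ethan-1-ol
Conditions: LiAlH4, THF, 0 °C
Reagents that add atoms: none
Why: Hydride reduction takes the ester and the aldehyde to the two primary alcohols and leaves the aryl and benzyl ethers alone.

Step 12
Reactants: 18 2-[5-(benzyloxy)-2-(hydroxymethyl)-3,4-dimethoxyphenoxy]-2-{4-(benzyloxy)-3-[(3S)-4-(benzyloxy)-3-methylbutyl]phenyl}ethan-1-ol
Product: 19 4-(benzyloxy)-6-({1-[4-(benzyloxy)-3-[(3S)-4-(benzyloxy)-3-methylbutyl]phenyl]-2-oxoethyl}oxy)-2,3-dimethoxybenzaldehyde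
Conditions: Dess–Martin periodinane (2.5 equiv), pyridine, CH2Cl2, 0 °C → rt; short silica plug, used the same day
Reagents that add atoms: none
Why: Dess–Martin oxidation converts both primary alcohols to aldehydes under nearly neutral conditions, which should spare the enolisable α-aryloxy aldehyde from aldol reactions.

Step 13
Reactants: 19 4-(benzyloxy)-6-({1-[4-(benzyloxy)-3-[(3S)-4-(benzyloxy)-3-methylbutyl]phenyl]-2-oxoethyl}oxy)-2,3-dimethoxybenzaldehyde
Product: 20 7-(benzyloxy)-2-{4-(benzyloxy)-3-[(3S)-4-(benzyloxy)-3-methylbutyl]phenyl}-3-hydroxy-5,6-dimethoxychroman-4-one (mixture at C2 and C3)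
Conditions: 2-(pentafluorophenyl)-6,7-dihydro-5H-pyrrolo[2,1-c][1,2,4]triazol-2-ium BF4 (15 mol %), Et3N (15 mol %), degassed toluene (0.02 M), rt, Ar
Reagents that add atoms: none
Why: The carbene freed from the triazolium salt adds to a formyl group of 19, proton transfer gives the Breslow enaminol, its nucleophilic carbon attacks the second formyl group, and collapse of the adduct releases the carbene and leaves the acyloin. The closest known reaction is the carbene-catalysed intramolecular crossed benzoin of O-tethered salicylaldehyde carbonyl compounds to 3-hydroxychroman-4-ones. The pyranone ring closes 6-exo-trig, with the new C3–C4 bond inside the ring and the acceptor C=O outside it. C3 is a new stereocentre and C2 is already a mixture; neither is controlled, and both are erased in step 14. The step needs ring closure to outrun intermolecular benzoin, base-induced 5-exo aldol of the enolisable aldehyde onto the aryl aldehyde, and loss of the A-ring aryloxide from a Breslow intermediate formed at the aliphatic aldehyde; the six-atom tether with high dilution, the weak catalytic base, the α-branching that slows carbene addition at the aliphatic formyl group, and the electron-rich trialkoxy aryloxide (a poor leaving group) are meant to secure this. Which aldehyde acts as donor does not matter, since a regioisomeric acyloin would be oxidised to the same dione in step 14.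

Step 14
Reactants: 20 7-(benzyloxy)-2-{4-(benzyloxy)-3-[(3S)-4-(benzyloxy)-3-methylbutyl]phenyl}-3-hydroxy-5,6-dimethoxychroman-4-one
Product: 22 7-(benzyloxy)-2-{4-(benzyloxy)-3-[(3S)-4-(benzyloxy)-3-methylbutyl]phenyl}-3-hydroxy-5,6-dimethoxy-4H-chromen-4-one, via chroman-3,4-dione 21 (not isolated)
Conditions: I2 (1.2 equiv), KOAc, AcOH, 90 °C
Reagents that add atoms: none
Why: Classical iodine–acetate dehydrogenation of a dihydroflavonol, in which the acyloin is oxidised through its enediol to the 3,4-dione, which tautomerises through C2–H to the 3-hydroxychromone.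

Step 15
Reactants: 22 7-(benzyloxy)-2-{4-(benzyloxy)-3-[(3S)-4-(benzyloxy)-3-methylbutyl]phenyl}-3-hydroxy-5,6-dimethoxy-4H-chromen-4-one
Product: 23 3,7-dihydroxy-2-{4-hydroxy-3-[(3S)-4-hydroxy-3-methylbutyl]phenyl}-5,6-dimethoxy-4H-chromen-4-one (CNP0253239.1)
Conditions: H2 (1 atm), 10% Pd/C, EtOAc/MeOH, rt
Reagents that add atoms: none
Why: Catalytic hydrogenolysis cleaves the two aryl benzyl ethers and the alkyl benzyl ether, while the chromone C2=C3 bond and the methyl ethers should not react at one atmosphere.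

**Compound list**

1 | methyl (R)-3-hydroxy-2-methylpropanoate | COC(=O)[C@H](C)CO | starting material
2 | methyl (R)-3-(benzyloxy)-2-methylpropanoate | COC(=O)[C@H](C)COCc1ccccc1 | intermediate
3 | (R)-3-(benzyloxy)-2-methylpropanal | O=C[C@H](C)COCc1ccccc1 | intermediate
4 | benzyl (2S)-2-methylbut-3-en-1-yl ether | C=C[C@H](C)COCc1ccccc1 | intermediate
5 | methyl 2-(3-bromo-4-hydroxyphenyl)acetate | COC(=O)Cc1ccc(O)c(Br)c1 | starting material
6 | methyl 2-[4-(benzyloxy)-3-bromophenyl]acetate | COC(=O)Cc1ccc(OCc2ccccc2)c(Br)c1 | intermediate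
7 | 9-[(3S)-4-(benzyloxy)-3-methylbutyl]-9-borabicyclo[3.3.1]nonane | C[C@@H](CCB1C2CCCC1CCC2)COCc1ccccc1 | intermediate (not isolated)
8 | methyl 2-{4-(benzyloxy)-3-[(3S)-4-(benzyloxy)-3-methylbutyl]phenyl}acetate | COC(=O)Cc1ccc(OCc2ccccc2)c(CC[C@H](C)COCc2ccccc2)c1 | intermediate
9 | trimethylsilyl ketene acetal of 8 (alkene geometry undefined) | COC(O[Si](C)(C)C)=Cc1ccc(OCc2ccccc2)c(CC[C@H](C)COCc2ccccc2)c1 | intermediate (not isolated)
10 | methyl 2-bromo-2-{4-(benzyloxy)-3-[(3S)-4-(benzyloxy)-3-methylbutyl]phenyl}acetate | COC(=O)C(Br)c1ccc(OCc2ccccc2)c(CC[C@H](C)COCc2ccccc2)c1 | intermediate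
11 | 3-hydroxy-4,5-dimethoxybenzaldehyde | COc1cc(C=O)cc(O)c1OC | starting material
12 | 3-hydroxy-4,5-dimethoxyphenyl formate | O=COc1cc(O)c(OC)c(OC)c1 | intermediate (not isolated)
13 | 4,5-dimethoxybenzene-1,3-diol | COc1cc(O)cc(O)c1OC | intermediate
14 | N-(2,4-dihydroxy-5,6-dimethoxybenzylidene)-N-methylmethanaminium chloride | C[N+](C)=Cc1c(O)cc(O)c(OC)c1OC.[Cl-] | intermediate (not isolated)
15 | 4,6-dihydroxy-2,3-dimethoxybenzaldehyde | O=Cc1c(OC)c(OC)c(O)cc1O | intermediate
16 | 4-(benzyloxy)-6-hydroxy-2,3-dimethoxybenzaldehyde | O=Cc1c(OC)c(OC)c(OCc2ccccc2)cc1O | intermediate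
17 | methyl 2-[5-(benzyloxy)-2-formyl-3,4-dimethoxyphenoxy]-2-{4-(benzyloxy)-3-[(3S)-4-(benzyloxy)-3-methylbutyl]phenyl}acetate | COC(=O)C(Oc1cc(OCc2ccccc2)c(OC)c(OC)c1C=O)c1ccc(OCc2ccccc2)c(CC[C@H](C)COCc2ccccc2)c1 | intermediate
18 | 2-[5-(benzyloxy)-2-(hydroxymethyl)-3,4-dimethoxyphenoxy]-2-{4-(benzyloxy)-3-[(3S)-4-(benzyloxy)-3-methylbutyl]phenyl}ethan-1-ol | OCC(Oc1cc(OCc2ccccc2)c(OC)c(OC)c1CO)c1ccc(OCc2ccccc2)c(CC[C@H](C)COCc2ccccc2)c1 | intermediate
19 | 4-(benzyloxy)-6-({1-[4-(benzyloxy)-3-[(3S)-4-(benzyloxy)-3-methylbutyl]phenyl]-2-oxoethyl}oxy)-2,3-dimethoxybenzaldehyde | O=Cc1c(OC)c(OC)c(OCc2ccccc2)cc1OC(C=O)c1ccc(OCc2ccccc2)c(CC[C@H](C)COCc2ccccc2)c1 | intermediate (key-step precursor)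
20 | 7-(benzyloxy)-2-{4-(benzyloxy)-3-[(3S)-4-(benzyloxy)-3-methylbutyl]phenyl}-3-hydroxy-5,6-dimethoxychroman-4-one | COc1c(OCc2ccccc2)cc2OC(c3ccc(OCc4ccccc4)c(CC[C@H](C)COCc4ccccc4)c3)C(O)C(=O)c2c1OC | intermediate (key-step product)
21 | 7-(benzyloxy)-2-{4-(benzyloxy)-3-[(3S)-4-(benzyloxy)-3-methylbutyl]phenyl}-5,6-dimethoxychroman-3,4-dione | COc1c(OCc2ccccc2)cc2OC(c3ccc(OCc4ccccc4)c(CC[C@H](C)COCc4ccccc4)c3)C(=O)C(=O)c2c1OC | intermediate (not isolated)
22 | 7-(benzyloxy)-2-{4-(benzyloxy)-3-[(3S)-4-(benzyloxy)-3-methylbutyl]phenyl}-3-hydroxy-5,6-dimethoxy-4H-chromen-4-one | COc1c(OCc2ccccc2)cc2oc(-c3ccc(OCc4ccccc4)c(CC[C@H](C)COCc4ccccc4)c3)c(O)c(=O)c2c1OC | intermediate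
23 | 3,7-dihydroxy-2-{4-hydroxy-3-[(3S)-4-hydroxy-3-methylbutyl]phenyl}-5,6-dimethoxy-4H-chromen-4-one | COc1c(O)cc2oc(-c3ccc(O)c(CC[C@H](C)CO)c3)c(O)c(=O)c2c1OC | target

**Step count and risks**

Total steps: 15. Longest linear sequence: 11 steps (1, 2, 3, 5, 6, 10, 11, 12, 13, 14, 15, counted from compound 1).

Steps most likely to fail:

1. Step 13. The carbene may add mainly to the aliphatic aldehyde, and the Breslow intermediate formed there may expel the A-ring aryloxide (internal redox to an aryl ester). The base may also trigger a five-membered aldol closure, or the hindered aromatic aldehyde may not turn over. The fallback gives up the C3–C4 closure and builds the flavonol by known flavone chemistry; it sets out from 13 and 7 and comes back at 22.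
   - C-Acetylation of 13 with Ac2O/BF3·OEt2 should give 1-(4,6-dihydroxy-2,3-dimethoxyphenyl)ethan-1-one F1.
   - Selective benzylation of the para hydroxyl, as in step 9, should give 1-[4-(benzyloxy)-6-hydroxy-2,3-dimethoxyphenyl]ethan-1-one F2.
   - Commercial 3-bromo-4-hydroxybenzaldehyde is benzylated to 4-(benzyloxy)-3-bromobenzaldehyde F3.
   - F3 is coupled with alkylborane 7 under the conditions of step 5 to give 4-(benzyloxy)-3-[(3S)-4-(benzyloxy)-3-methylbutyl]benzaldehyde F4.
   - Claisen–Schmidt condensation of F2 and F4 (KOH, EtOH) should give the (E)-2'-hydroxychalcone F5.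
   - Oxidative cyclisation (I2 cat., DMSO, 120 °C) should give 7-(benzyloxy)-2-{4-(benzyloxy)-3-[(3S)-4-(benzyloxy)-3-methylbutyl]phenyl}-5,6-dimethoxy-4H-chromen-4-one F6.
   - Epoxidation of the C2=C3 bond with dimethyldioxirane should give the 2,3-epoxyflavanone F7, which opens with catalytic TsOH to the flavonol 22.
   - This path also removes steps 10–12.

2. Step 8. Formylation may also occur at the carbon between the two hydroxyls (poor positional selectivity), and the electron-rich resorcinol may decompose oxidatively during steps 7 and 8. The fallback never frees the resorcinol; it sets out from 11 and comes back at 16.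
   - Benzylation of 11 (BnBr, K2CO3) should give 3-(benzyloxy)-4,5-dimethoxybenzaldehyde F8.
   - Baeyer–Villiger oxidation with mCPBA should give 3-(benzyloxy)-4,5-dimethoxyphenyl formate F9.
   - Methanolysis (K2CO3, MeOH) should give 3-(benzyloxy)-4,5-dimethoxyphenol F10.
   - Magnesium-phenoxide-directed ortho-formylation (MgCl2, Et3N, paraformaldehyde, MeCN, reflux) should give 16. It is expected to favour the ortho position next to the methoxy group over the one next to the larger benzyloxy group, and the isomers should be separable.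

3. Step 10. The hindered, hydrogen-bonded phenoxide may alkylate slowly, and under base the product may cyclise by aldol attack of its ester enolate on the neighbouring formyl group. Step 6 may also over-brominate. The fallback forms the same C–O bond under neutral conditions; it sets out from 8 and 16 and comes back at 17.
   - The potassium enolate of 8 (KHMDS, THF, −78 °C) is hydroxylated with 2-(phenylsulfonyl)-3-phenyloxaziridine to give methyl 2-{4-(benzyloxy)-3-[(3S)-4-(benzyloxy)-3-methylbutyl]phenyl}-2-hydroxyacetate F11.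
   - Mitsunobu etherification of F11 with the acidic phenol 16 (PPh3, DIAD, THF, 0 °C → rt) should give 17.

**Further compounds**

F1 | step 13 | 1-(4,6-dihydroxy-2,3-dimethoxyphenyl)ethan-1-one | CC(=O)c1c(OC)c(OC)c(O)cc1O
F2 | step 13 | 1-[4-(benzyloxy)-6-hydroxy-2,3-dimethoxyphenyl]ethan-1-one | CC(=O)c1c(OC)c(OC)c(OCc2ccccc2)cc1O
F3 | step 13 | 4-(benzyloxy)-3-bromobenzaldehyde | O=Cc1ccc(OCc2ccccc2)c(Br)c1
F4 | step 13 | 4-(benzyloxy)-3-[(3S)-4-(benzyloxy)-3-methylbutyl]benzaldehyde | O=Cc1ccc(OCc2ccccc2)c(CC[C@H](C)COCc2ccccc2)c1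
F5 | step 13 | (E)-1-[4-(benzyloxy)-6-hydroxy-2,3-dimethoxyphenyl]-3-{4-(benzyloxy)-3-[(3S)-4-(benzyloxy)-3-methylbutyl]phenyl}prop-2-en-1-one | O=C(/C=C/c1ccc(OCc2ccccc2)c(CC[C@H](C)COCc2ccccc2)c1)c1c(OC)c(OC)c(OCc2ccccc2)cc1O
F6 | step 13 | 7-(benzyloxy)-2-{4-(benzyloxy)-3-[(3S)-4-(benzyloxy)-3-methylbutyl]phenyl}-5,6-dimethoxy-4H-chromen-4-one | COc1c(OCc2ccccc2)cc2oc(-c3ccc(OCc4ccccc4)c(CC[C@H](C)COCc4ccccc4)c3)cc(=O)c2c1OC
F7 | step 13 | 2,3-epoxide of F6 (2,3-epoxyflavanone, both epoxide configurations) | COc1c(OCc2ccccc2)cc2OC3(c4ccc(OCc5ccccc5)c(CC[C@H](C)COCc5ccccc5)c4)OC3C(=O)c2c1OC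
F8 | step 8 | 3-(benzyloxy)-4,5-dimethoxybenzaldehyde | COc1cc(C=O)cc(OCc2ccccc2)c1OC
F9 | step 8 | 3-(benzyloxy)-4,5-dimethoxyphenyl formate | O=COc1cc(OCc2ccccc2)c(OC)c(OC)c1
F10 | step 8 | 3-(benzyloxy)-4,5-dimethoxyphenol | COc1cc(O)cc(OCc2ccccc2)c1OC
F11 | step 10 | methyl 2-{4-(benzyloxy)-3-[(3S)-4-(benzyloxy)-3-methylbutyl]phenyl}-2-hydroxyacetate | COC(=O)C(O)c1ccc(OCc2ccccc2)c(CC[C@H](C)COCc2ccccc2)c1
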